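Count how many whole charges of target the over-reaction can clear in the time allowed, before arguing about any curve.

| setting | Wednesday's | Sunday's | Monday's | dawn | autumn |
|---|---|---|---|---|---|
| starting material | 0.80 M | 0.80 M | 1.6 M | 0.80 M | 0.80 M |
| target | 0.0080 M | 0.012 M | 0.016 M | 0.0160 M | 0.0160 M |
| temperature | 30 °C | 41 °C | 30 °C | 25 °C | 45 °C |
| remark | run made earlier | run made earlier | run made earlier |  |  |
| time |  |  |  | 20 min | 20 min |

- Wednesday's (time / min: target / %, over-reaction product / %): 3.00: 84.7, 7.0; 6.00: 77.8, 16.4; 8.00: 74.2, 22.1; 12.0: 64.7, 32.7; 15.0: 57.2, 39.8; 20.0: 44.1, 53.7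
- Sunday's (time / min: target / %, over-reaction product / %): 1.33: 80.6, 11.7; 2.50: 72.6, 20.9; 4.00: 61.4, 30.3; 5.00: 53.3, 42.5; 6.00: 46.4, 53.1; 10.0: 20.0, 78.7
- Monday's (time / min: target / %, over-reaction product / %): 4.00: 89.6, 5.3; 8.00: 87.1, 9.6; 12.0: 82.2, 15.9; 15.0: 76.6, 21.0; 20.0: 72.2, 27.7

(standard deviation of a reading: 1 percentage point)

- a reading or a percentage of target counts all its forms, free or not

- which one finishes higher in share of target in all that became target or over-reaction product ("neither" within 2 percentage points) (dawn / autumn / neither)
- share of target in all that became target or over-reaction product, dawn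
- share of target in all that became target or over-reaction product, autumn

Two chemists read these peaks differently. The first holds that target decays in proportion to what is there (first-order), and Wednesday's run gives him a constant of 0.0384 min⁻¹. The second answers with Monday's run: twice the charge, yet a smaller constant, 0.0135 min⁻¹. Meanwhile over-reaction product rises at a reading of 0.0220 M min⁻¹ on Wednesday and 0.0224 M min⁻¹ on Monday. So she holds to a constant drain (zero-order).

Both take temperature from Sunday's run, whose drain of 0.0887 min⁻¹ of the charge stands against Wednesday's 0.0275 min⁻¹, and both let each degree multiply the pace by one factor. For dawn she gets 0.0161 min⁻¹, and over 20 min that makes 0.323: this pace times the time, in charges, is the drain count. Dawn's share should then be near 67.7%. Autumn's pace of 0.136 min⁻¹ gives a count of 2.71, above one, so her line reaches zero inside the time. The first chemist's decay gives 63.7% for dawn and 2.25% for autumn.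

The forecast is on her side, “the over-reaction looks zero-order”, though from paces of its own. It puts dawn higher, at 68% (60% to 75%), with autumn at 0.2% (0% to 3%).

The flask gives 68.1% for dawn and 0.281% for autumn, and dawn finishes higher; the first chemist's autumn figure stands far above that.

    starting material → target (k = 0.00190 min⁻¹, Ea = 99.0 kJ mol⁻¹)
    starting material ⇌ dormant form (K = 2.60, k = 0.0610 min⁻¹, Ea = 77.0 kJ mol⁻¹, ΔH = 4.00 kJ mol⁻¹)
    starting material + target → 2 target (k = 6.70 M⁻¹ min⁻¹, Ea = 46.0 kJ mol⁻¹)
    crystals ⇌ target, rate k4*(cs4 - [target]) while solid is left; crystals form when [target] > cs4 (solubility = 0.260 M, k = 5.80 min⁻¹)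
    target → over-reaction product (k = 0.0490 min⁻¹, Ea = 81.0 kJ mol⁻¹)
    (constants at 25 °C)

In dawn at 0.741 min, starting material halves in 0.29 min by the step with target, dissolved target in 14 min by over-reaction. In dawn, target is made early, with 99.1% of the step with target behind it by 10.0 min, and over-reaction then runs evenly, with 50% of its turnover done by 10.0 min and crystals still at 35.0% at 20.0 min: the even drain that dawn's count of 0.323 assumes. The first chemist's decay has its region where crystals stand at 0%: autumn's target bends from 6.25% at 10.0 min to 0.281% at 20.0 min. Stopped at 16.8 min or 23.2 min instead, dawn's share has moved 5 points.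

For the repeat of dawn at 0 °C, the count is 0.0225, a share near 97.8%. That flask gives 98.5%, with 1.47% over-reaction product.

The data were generated by integration on assumed constants, and the scatter is random.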